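**Plan**

1. Cuts, in retrosynthetic order: first the O–CH(aryl) bond of the tetrahydrofuran ring that carries the 4-hydroxy-3,5-dimethoxyphenyl group, back to a benzylic CH2 and a CH2OH (tetrahydrofuran 23). Then the other benzylic C–O bond and the bond from that benzylic carbon to the ring-fusion carbon (aldol of lactone 9 with aldehyde 19). Then the benzyl–lactone bond (aryl cuprate opening of cyclopropane lactone 5). In the side chain, the C(OH)–C(OAr) bond (Evans aldol) and the aryl–CHO bond.
2. Forward: epichlorohydrin + malonate give bicyclic lactone 5, which is opened by the aryl Grignard/CuI to 7 and decarboxylated to 9. Separately 10 + 11 → 12 → 15 → 16 → 17 → 19 (complete, silylated side chain). Then 9 + 19 → 21 → 22, acid closes the first tetrahydrofuran ring (23), oxidation closes the second and last ring (25), and desilylation gives 26.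
3. Stereochemistry: the lactone C4 (later a ring-fusion carbon) comes from (S)-epichlorohydrin. The second ring-fusion carbon is set by aldol addition anti to the benzyl group. The guaiacyl-side benzylic carbon is set by a stereoconvergent cation closure (aryl trans to CH2OH). The last benzylic carbon is set in the key step. Both side-chain centres (1S,2S, threo) come from the (R)-4-benzyloxazolidinone.
4. Enabling feature: in 23 the only free phenol is the 4-OH of the 3,5-dimethoxyphenyl ring, para to the benzylic CH2 on C4 of the tetrahydrofuran, with both ortho carbons blocked by OMe. The CH2OH on C3 is cis to that arm and five atoms away. Oxidation therefore gives one p-quinone methide, and one hydroxyl can close onto it.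
5. Helpers: the benzylic carbon is kept at the CH2 level until the key step, and the other phenol and the side-chain diol are silyl-capped; the silyl groups come off in step 14.

Key step: step 13

Abbreviations: TBS = tert-butyldimethylsilyl; Ar1 = 4-{[(1S,2S)-1,3-bis(TBS-oxy)-1-(4-TBS-oxy-3-methoxyphenyl)propan-2-yl]oxy}-3-methoxyphenyl.

Assumption (chemistry): the carbinol carbon made in step 10 is carried as both epimers, because it is planarised as a benzylic cation in step 12.

**Route**

Step 1
Reactants: 1 4-bromo-2,6-dimethoxyphenol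
Product: 2 (4-bromo-2,6-dimethoxyphenoxy)(tert-butyl)dimethylsilane
Conditions: TBSCl, imidazole, DMF, rt
Reagents that add atoms: tert-butyldimethylsilyl chloride (TBSCl), CC(C)(C)[Si](C)(C)Cl
Why: Silyl ether formation masks the acidic phenol so that the aryl bromide can be converted into a Grignard reagent.

Step 2
Reactants: 3 (S)-epichlorohydrin; 4 diethyl malonate
Product: 5 ethyl (1R,5S)-2-oxo-3-oxabicyclo[3.1.0]hexane-1-carboxylate
Conditions: NaOEt, EtOH, 0 °C to reflux
Reagents that add atoms: none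
Why: Malonate alkylation–cyclopropanation–lactonisation cascade (epoxide opening at CH2, re-closure of an epoxide with loss of chloride, 3-exo-tet cyclopropane closure with inversion, lactonisation), which turns the stereocentre of 3 into the ring-fusion CH (5S) of the cis-fused bicycle.

Step 3
Reactants: 2 (4-bromo-2,6-dimethoxyphenoxy)(tert-butyl)dimethylsilane; 5 ethyl (1R,5S)-2-oxo-3-oxabicyclo[3.1.0]hexane-1-carboxylate
Product: 7 ethyl (3R,4S)-4-[4-(TBS-oxy)-3,5-dimethoxybenzyl]-2-oxotetrahydrofuran-3-carboxylate, via aryl Grignard reagent 6 (not isolated)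
Conditions: Mg, THF, reflux; then CuI (10 mol %), 5, THF, −30 to 0 °C; aq. NH4Cl
Reagents that add atoms: none
Why: Strain-release homoconjugate addition: the aryl cuprate attacks the CH2 of the doubly activated cyclopropane in an SN2 manner to give a malonate-type enolate, the ring-fusion stereocentre is untouched and protonation gives the trans lactone.

Step 4
Reactants: 7 ethyl (3R,4S)-4-[4-(TBS-oxy)-3,5-dimethoxybenzyl]-2-oxotetrahydrofuran-3-carboxylate
Product: 9 (S)-4-(4-hydroxy-3,5-dimethoxybenzyl)dihydrofuran-2(3H)-one, via carboxy lactone 8 (not isolated)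
Conditions: 2 M NaOH, MeOH, 50 °C (argon); 3 M HCl to pH 1; then toluene, reflux
Reagents that add atoms: none
Why: Saponification (which also cleaves the base-labile aryl silyl ether), relactonisation on acidification and thermal decarboxylation of the malonic-type acid; the remaining stereocentre is not enolisable and is retained.

Step 5
Reactants: 10 4-bromo-2-methoxyphenol; 11 (R)-4-benzyl-3-(chloroacetyl)oxazolidin-2-one
Product: 12 (R)-4-benzyl-3-[(4-bromo-2-methoxyphenoxy)acetyl]oxazolidin-2-one
Conditions: K2CO3, MeCN, 40 °C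
Reagents that add atoms: none
Why: Williamson ether synthesis, the phenoxide displacing the carbonyl-activated primary chloride faster than it attacks the imide carbonyl.

Step 6
Reactants: 12 (R)-4-benzyl-3-[(4-bromo-2-methoxyphenoxy)acetyl]oxazolidin-2-one; 13 4-(TBS-oxy)-3-methoxybenzaldehyde
Product: 15 (R)-4-benzyl-3-[(2R,3S)-2-(4-bromo-2-methoxyphenoxy)-3-(4-TBS-oxy-3-methoxyphenyl)-3-hydroxypropanoyl]oxazolidin-2-one, via Z boron enolate 14 (not isolated)
Conditions: Bu2BOTf, iPr2NEt, CH2Cl2, −78 to 0 °C; then 13, −78 to 0 °C; H2O2, MeOH, pH 7 buffer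
Reagents that add atoms: none
Why: Evans syn-aldol reaction: the Z dibutylboron enolate reacts through a closed chair transition state on the enolate face not shielded by the benzyl group of the (R)-auxiliary, setting both centres (2R,3S, the threo arrangement of the final ether).

Step 7
Reactants: 15 (R)-4-benzyl-3-[(2R,3S)-2-(4-bromo-2-methoxyphenoxy)-3-(4-TBS-oxy-3-methoxyphenyl)-3-hydroxypropanoyl]oxazolidin-2-one
Product: 16 (1S,2S)-2-(4-bromo-2-methoxyphenoxy)-1-(4-TBS-oxy-3-methoxyphenyl)propane-1,3-diol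
Conditions: LiBH4, H2O (1 equiv), Et2O/THF, 0 °C
Reagents that add atoms: none
Why: Reductive cleavage of the N-acyl oxazolidinone by borohydride gives the primary alcohol and releases the auxiliary without touching either stereocentre.

Step 8
Reactants: 16 (1S,2S)-2-(4-bromo-2-methoxyphenoxy)-1-(4-TBS-oxy-3-methoxyphenyl)propane-1,3-diol
Product: 17 4-bromo-1-{[(1S,2S)-1,3-bis(TBS-oxy)-1-(4-TBS-oxy-3-methoxyphenyl)propan-2-yl]oxy}-2-methoxybenzene
Conditions: TBSOTf (2.5 equiv), 2,6-lutidine, CH2Cl2, −78 to 0 °C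
Reagents that add atoms: tert-butyldimethylsilyl triflate (TBSOTf), CC(C)(C)[Si](C)(C)OS(=O)(=O)C(F)(F)F
Why: Silyl ether formation on both hydroxyls (the triflate is needed for the hindered benzylic one) protects the diol against the organolithium, enolate, hydride and acid steps that follow.

Step 9
Reactants: 17 4-bromo-1-{[(1S,2S)-1,3-bis(TBS-oxy)-1-(4-TBS-oxy-3-methoxyphenyl)propan-2-yl]oxy}-2-methoxybenzene
Product: 19 Ar1-CHO (4-{[(1S,2S)-1,3-bis(TBS-oxy)-1-(4-TBS-oxy-3-methoxyphenyl)propan-2-yl]oxy}-3-methoxybenzaldehyde), via aryllithium 18 (not isolated)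
Conditions: n-BuLi, THF, −78 °C; then DMF; aq. NH4Cl
Reagents that add atoms: N,N-dimethylformamide (DMF), CN(C)C=O
Why: Bromine–lithium exchange followed by formylation with DMF (Bouveault aldehyde synthesis), the exchange at −78 °C being faster than any attack on the silyl ethers.

Step 10
Reactants: 9 (S)-4-(4-hydroxy-3,5-dimethoxybenzyl)dihydrofuran-2(3H)-one; 19 Ar1-CHO
Product: 21 (3R,4S)-3-[hydroxy(Ar1)methyl]-4-(4-hydroxy-3,5-dimethoxybenzyl)dihydrofuran-2(3H)-one (both carbinol epimers), via dilithio enolate 20 (not isolated)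
Conditions: LiN(iPr)2 (2.2 equiv per 9), THF, −78 °C; then 19; AcOH
Reagents that add atoms: none
Why: Lactone enolate aldol addition in which the lithium phenoxide is a spectator and the enolate adds to the aldehyde on the face opposite the 4-benzyl group, setting the 3,4-trans relationship (3R).

Step 11
Reactants: 21 (3R,4S)-3-[hydroxy(Ar1)methyl]-4-(4-hydroxy-3,5-dimethoxybenzyl)dihydrofuran-2(3H)-one
Product: 22 (2S,3S)-2-[hydroxy(Ar1)methyl]-3-(4-hydroxy-3,5-dimethoxybenzyl)butane-1,4-diol (both carbinol epimers)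
Conditions: LiBH4, THF, 0 °C to rt
Reagents that add atoms: none
Why: Borohydride reduction of the lactone to the 1,4-diol, which leaves the silyl ethers and both ring stereocentres unchanged.

Step 12
Reactants: 22 (2S,3S)-2-[hydroxy(Ar1)methyl]-3-(4-hydroxy-3,5-dimethoxybenzyl)butane-1,4-diol
Product: 23 [(2R,3S,4S)-2-Ar1-4-(4-hydroxy-3,5-dimethoxybenzyl)tetrahydrofuran-3-yl]methanol
Conditions: camphorsulfonic acid (10 mol %), CH2Cl2, 0 °C; Et3N quench
Reagents that add atoms: none
Why: Acid-catalysed SN1 cycloetherification in which both carbinol epimers ionise to the same p-alkoxybenzyl cation and the CH2OH on C3 of the butane chain closes the five-membered ring with the aryl group anti to the neighbouring CH2OH (2,3-trans), the mild acid and short time keeping the slower Friedel–Crafts closure by the dimethoxyphenol ring from competing.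

Step 13
Reactants: 23 [(2R,3S,4S)-2-Ar1-4-(4-hydroxy-3,5-dimethoxybenzyl)tetrahydrofuran-3-yl]methanol
Product: 25 4-[(1R,3aS,4R,6aS)-4-Ar1-tetrahydro-1H,3H-furo[3,4-c]furan-1-yl]-2,6-dimethoxyphenol, via p-quinone methide 24 (not isolated)
Conditions: Ag2O (2.5 equiv), CH2Cl2, rt, dark; then pyridinium p-toluenesulfonate (5 mol %)
Reagents that add atoms: none
Why: Ag2O removes two electrons and two protons (the phenolic H and one benzylic H) from the only free phenol to give p-quinone methide 24, and the primary hydroxyl on the neighbouring ring carbon then adds to its exocyclic carbon with rearomatisation (intramolecular oxa-1,6-conjugate addition). The closest known reaction types are the Ag2O oxidation of 4-alkyl-2,6-dimethoxyphenols to quinone methides and the hydroxyl-to-quinone-methide ring closures that follow oxidative phenol coupling in furofuran formation. The new tetrahydrofuran ring closes in the 5-exo-trig mode, the oxygen attacking the exocyclic terminus of a C=C whose other carbon lies outside the ring. The new benzylic centre (4R) is controlled by the substrate: the one-carbon tether permits only cis ring fusion, and allylic 1,3-strain holds the ring C–H in the plane of the quinone methide, so the oxygen adds to the face that leaves the aryl group exo (trans to the CH2 of the first ring); because 24 is planar at that carbon, no prior stereochemical information is needed there. The step needs chemoselective oxidation and a single nucleophile: the other two aryl oxygens are an alkyl ether and a silyl ether, which Ag2O does not oxidise, the two ortho methoxy groups block radical coupling on the ring, and the CH2OH is the only free hydroxyl in the molecule.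

Step 14
Reactants: 25 4-[(1R,3aS,4R,6aS)-4-Ar1-tetrahydro-1H,3H-furo[3,4-c]furan-1-yl]-2,6-dimethoxyphenol
Product: 26 (1S,2S)-1-(4-hydroxy-3-methoxyphenyl)-2-{4-[(1R,3aS,4R,6aS)-4-(4-hydroxy-3,5-dimethoxyphenyl)tetrahydro-1H,3H-furo[3,4-c]furan-1-yl]-2-methoxyphenoxy}propane-1,3-diol (target)
Conditions: Bu4NF, AcOH (1:1, 4 equiv), THF, 0 °C to rt
Reagents that add atoms: none
Why: Fluoride-mediated desilylation of the aryl, primary and secondary benzylic silyl ethers, the acetic acid buffer keeping the p-hydroxybenzylic positions from base-induced quinone methide chemistry.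

**Compound list**

1 | 4-bromo-2,6-dimethoxyphenol | COc1cc(Br)cc(OC)c1O | starting material
2 | (4-bromo-2,6-dimethoxyphenoxy)(tert-butyl)dimethylsilane | COc1cc(Br)cc(OC)c1O[Si](C)(C)C(C)(C)C | intermediate
3 | (S)-epichlorohydrin | ClC[C@@H]1CO1 | starting material
4 | diethyl malonate | CCOC(=O)CC(=O)OCC | starting material
5 | ethyl (1R,5S)-2-oxo-3-oxabicyclo[3.1.0]hexane-1-carboxylate | O=C1OC[C@H]2C[C@@]12C(=O)OCC | intermediate
6 | [4-(TBS-oxy)-3,5-dimethoxyphenyl]magnesium bromide | COc1cc([Mg]Br)cc(OC)c1O[Si](C)(C)C(C)(C)C | intermediate (not isolated)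
7 | ethyl (3R,4S)-4-[4-(TBS-oxy)-3,5-dimethoxybenzyl]-2-oxotetrahydrofuran-3-carboxylate | O=C1OC[C@@H](Cc2cc(OC)c(O[Si](C)(C)C(C)(C)C)c(OC)c2)[C@@H]1C(=O)OCC | intermediate
8 | (3R,4S)-4-(4-hydroxy-3,5-dimethoxybenzyl)-2-oxotetrahydrofuran-3-carboxylic acid | O=C1OC[C@@H](Cc2cc(OC)c(O)c(OC)c2)[C@@H]1C(=O)O | intermediate (not isolated)
9 | (S)-4-(4-hydroxy-3,5-dimethoxybenzyl)dihydrofuran-2(3H)-one | O=C1OC[C@@H](Cc2cc(OC)c(O)c(OC)c2)C1 | intermediate
10 | 4-bromo-2-methoxyphenol | COc1cc(Br)ccc1O | starting material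
11 | (R)-4-benzyl-3-(chloroacetyl)oxazolidin-2-one | O=C(CCl)N1[C@H](Cc2ccccc2)COC1=O | starting material
12 | (R)-4-benzyl-3-[(4-bromo-2-methoxyphenoxy)acetyl]oxazolidin-2-one | O=C(COc1ccc(Br)cc1OC)N1[C@H](Cc2ccccc2)COC1=O | intermediate
13 | 4-(TBS-oxy)-3-methoxybenzaldehyde | COc1cc(C=O)ccc1O[Si](C)(C)C(C)(C)C | starting material
14 | Z dibutylboron enolate of 12 | CCCCB(CCCC)O/C(=C\Oc1ccc(Br)cc1OC)N1[C@H](Cc2ccccc2)COC1=O | intermediate (not isolated)
15 | (R)-4-benzyl-3-[(2R,3S)-2-(4-bromo-2-methoxyphenoxy)-3-(4-TBS-oxy-3-methoxyphenyl)-3-hydroxypropanoyl]oxazolidin-2-one | COc1cc([C@H](O)[C@H](C(=O)N2[C@H](Cc3ccccc3)COC2=O)Oc2ccc(Br)cc2OC)ccc1O[Si](C)(C)C(C)(C)C | intermediate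
16 | (1S,2S)-2-(4-bromo-2-methoxyphenoxy)-1-(4-TBS-oxy-3-methoxyphenyl)propane-1,3-diol | COc1cc([C@H](O)[C@H](CO)Oc2ccc(Br)cc2OC)ccc1O[Si](C)(C)C(C)(C)C | intermediate
17 | 4-bromo-1-{[(1S,2S)-1,3-bis(TBS-oxy)-1-(4-TBS-oxy-3-methoxyphenyl)propan-2-yl]oxy}-2-methoxybenzene | COc1cc([C@H](O[Si](C)(C)C(C)(C)C)[C@H](CO[Si](C)(C)C(C)(C)C)Oc2ccc(Br)cc2OC)ccc1O[Si](C)(C)C(C)(C)C | intermediate
18 | aryllithium from 17 (Ar1-Li) | COc1cc([C@H](O[Si](C)(C)C(C)(C)C)[C@H](CO[Si](C)(C)C(C)(C)C)Oc2ccc([Li])cc2OC)ccc1O[Si](C)(C)C(C)(C)C | intermediate (not isolated)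
19 | Ar1-CHO, 4-{[(1S,2S)-1,3-bis(TBS-oxy)-1-(4-TBS-oxy-3-methoxyphenyl)propan-2-yl]oxy}-3-methoxybenzaldehyde | COc1cc([C@H](O[Si](C)(C)C(C)(C)C)[C@H](CO[Si](C)(C)C(C)(C)C)Oc2ccc(C=O)cc2OC)ccc1O[Si](C)(C)C(C)(C)C | intermediate
20 | dilithio phenoxide enolate of 9 | [Li]Oc1c(OC)cc(C[C@@H]2COC(O[Li])=C2)cc1OC | intermediate (not isolated)
21 | (3R,4S)-3-[hydroxy(Ar1)methyl]-4-(4-hydroxy-3,5-dimethoxybenzyl)dihydrofuran-2(3H)-one, both carbinol epimers | COc1cc([C@H](O[Si](C)(C)C(C)(C)C)[C@H](CO[Si](C)(C)C(C)(C)C)Oc2ccc(C(O)[C@@H]3C(=O)OC[C@H]3Cc4cc(OC)c(O)c(OC)c4)cc2OC)ccc1O[Si](C)(C)C(C)(C)C | intermediate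
22 | (2S,3S)-2-[hydroxy(Ar1)methyl]-3-(4-hydroxy-3,5-dimethoxybenzyl)butane-1,4-diol, both carbinol epimers | COc1cc([C@H](O[Si](C)(C)C(C)(C)C)[C@H](CO[Si](C)(C)C(C)(C)C)Oc2ccc(C(O)[C@H](CO)[C@@H](CO)Cc3cc(OC)c(O)c(OC)c3)cc2OC)ccc1O[Si](C)(C)C(C)(C)C | intermediate
23 | [(2R,3S,4S)-2-Ar1-4-(4-hydroxy-3,5-dimethoxybenzyl)tetrahydrofuran-3-yl]methanol | COc1cc([C@H](O[Si](C)(C)C(C)(C)C)[C@H](CO[Si](C)(C)C(C)(C)C)Oc2ccc([C@@H]3OC[C@@H](Cc4cc(OC)c(O)c(OC)c4)[C@H]3CO)cc2OC)ccc1O[Si](C)(C)C(C)(C)C | intermediate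
24 | p-quinone methide of 23 (4-ylidenemethyl-2,6-dimethoxycyclohexa-2,5-dienone) | COc1cc([C@H](O[Si](C)(C)C(C)(C)C)[C@H](CO[Si](C)(C)C(C)(C)C)Oc2ccc([C@@H]3OC[C@@H](C=C4C=C(OC)C(=O)C(OC)=C4)[C@H]3CO)cc2OC)ccc1O[Si](C)(C)C(C)(C)C | intermediate (not isolated)
25 | 4-[(1R,3aS,4R,6aS)-4-Ar1-tetrahydro-1H,3H-furo[3,4-c]furan-1-yl]-2,6-dimethoxyphenol | COc1cc([C@H](O[Si](C)(C)C(C)(C)C)[C@H](CO[Si](C)(C)C(C)(C)C)Oc2ccc([C@@H]3OC[C@@H]4[C@H]3CO[C@H]4c3cc(OC)c(O)c(OC)c3)cc2OC)ccc1O[Si](C)(C)C(C)(C)C | intermediate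
26 | (1S,2S)-1-(4-hydroxy-3-methoxyphenyl)-2-{4-[(1R,3aS,4R,6aS)-4-(4-hydroxy-3,5-dimethoxyphenyl)tetrahydro-1H,3H-furo[3,4-c]furan-1-yl]-2-methoxyphenoxy}propane-1,3-diol | COc1cc([C@H](O)[C@H](CO)Oc2ccc([C@@H]3OC[C@@H]4[C@H]3CO[C@H]4c3cc(OC)c(O)c(OC)c3)cc2OC)ccc1O | target

**Count and risks**

Total steps: 14. Longest linear sequence: 10 steps (steps 5–9, then 10–14); the lactone branch (steps 1–4) joins at step 10.

Steps most likely to fail:

1. Step 13 (key step). The quinone methide may tautomerise to the styrene-type alkene by loss of the ring C–H, be captured intermolecularly or oligomerise before the hydroxyl closes the ring, and the facial selectivity of the closure may be incomplete. Fallback: oxidation and ring closure are separated. Setting out from 23, the oxidation is run with Ag2O in MeOH/CH2Cl2, so that the solvent captures the quinone methide at once and gives the benzylic methyl ether of 23, F1 (both epimers). Camphorsulfonic acid (catalytic) in CH2Cl2 then ionises this p-hydroxybenzyl ether reversibly, and the primary hydroxyl closes the ring by acid-catalysed SN1 transetherification under equilibrating conditions. The route is rejoined at 25.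

2. Step 10. Enolisation of the phenol-bearing lactone may be incomplete, or the dilithio species may aggregate or precipitate, so that the aldehyde is recovered or the aldolate reverts. Fallback: the phenol is masked instead of carried as its salt. Setting out from 9, Me3SiCl and Et3N give the aryl trimethylsilyl ether of 9, F2. One equivalent of LiN(iPr)2 and aldehyde 19 then give the O-silylated aldol adduct, F3. Aqueous citric acid work-up cleaves the labile aryl silyl ether, and the route is rejoined at 21.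

3. Step 5. The phenoxide may attack the exocyclic imide carbonyl (acyl transfer with loss of the auxiliary) instead of displacing chloride, and the chloroacetyl imide may decompose under carbonate. Fallback: the ether bond is made before the auxiliary is attached. Setting out from 10, alkylation with tert-butyl bromoacetate (K2CO3, acetone) gives tert-butyl (4-bromo-2-methoxyphenoxy)acetate, F4. CF3CO2H in CH2Cl2 gives (4-bromo-2-methoxyphenoxy)acetic acid, F5. Pivaloyl chloride and Et3N convert it into the mixed pivalic anhydride, F6, which acylates (R)-4-benzyloxazolidin-2-one in the presence of LiCl. The route is rejoined at 12.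

**Further compounds**

F1 | step 13 | [(2R,3S,4S)-2-Ar1-4-[(4-hydroxy-3,5-dimethoxyphenyl)(methoxy)methyl]tetrahydrofuran-3-yl]methanol, both epimers at the methoxy carbon | COc1cc([C@H](O[Si](C)(C)C(C)(C)C)[C@H](CO[Si](C)(C)C(C)(C)C)Oc2ccc([C@@H]3OC[C@@H](C(OC)c4cc(OC)c(O)c(OC)c4)[C@H]3CO)cc2OC)ccc1O[Si](C)(C)C(C)(C)C
F2 | step 10 | (S)-4-[3,5-dimethoxy-4-(trimethylsilyloxy)benzyl]dihydrofuran-2(3H)-one | O=C1OC[C@@H](Cc2cc(OC)c(O[Si](C)(C)C)c(OC)c2)C1
F3 | step 10 | (3R,4S)-3-[hydroxy(Ar1)methyl]-4-[3,5-dimethoxy-4-(trimethylsilyloxy)benzyl]dihydrofuran-2(3H)-one, both carbinol epimers | COc1cc([C@H](O[Si](C)(C)C(C)(C)C)[C@H](CO[Si](C)(C)C(C)(C)C)Oc2ccc(C(O)[C@@H]3C(=O)OC[C@H]3Cc4cc(OC)c(O[Si](C)(C)C)c(OC)c4)cc2OC)ccc1O[Si](C)(C)C(C)(C)C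
F4 | step 5 | tert-butyl (4-bromo-2-methoxyphenoxy)acetate | COc1cc(Br)ccc1OCC(=O)OC(C)(C)C
F5 | step 5 | (4-bromo-2-methoxyphenoxy)acetic acid | COc1cc(Br)ccc1OCC(=O)O
F6 | step 5 | (4-bromo-2-methoxyphenoxy)acetic pivalic anhydride | COc1cc(Br)ccc1OCC(=O)OC(=O)C(C)(C)C
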